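## The problem

The target 24 is a flavone whose ring A is substituted at every position but C6: OMe at C5, a free OH at C7, and at C8 a C–C bond to C2' of an otherwise unsubstituted piperidine with a free NH. C2' is the only stereocentre and reads R (N1' > C8 > C3' > H). Nothing else in the molecule can relay it, so it has to come from an external chiral source while the crowded C8 carbon is still an accessible aldehyde carbon. The C2'–N1' bond is benzylic and sits ortho and para to three oxygens for as long as ring A is a phloroglucinol ether. Hot acid can ionise it (retro-Mannich, ortho-quinone methide) and strong base can deprotonate C2' once nitrogen bears a carbamate, and either event erases the stereocentre. The 5-OMe group, peri to the C4 carbonyl, is lost to strong Lewis acids, the pyranone opens in strong base, and the secondary amine has to be masked during every acylation and organometallic step. Before ring C exists, the 2,6-dioxygenated 4-methoxyphenyl group is locally symmetric: its two free CH positions are equivalent, and only the oxygen next to an acyl group can close ring C, so the 5,7,8-pattern arises without a regiochemical choice. The feature that opens the key step is the piperidine itself: C3' to C6' carry no substituent, and the C4'–C5' bond lies opposite nitrogen and away from the stereocentre and the aryl group. It can therefore be made as an alkene from an allyl arm on N1' and a homoallyl arm on C2', and then saturated.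

## Retrosynthesis

**Ring C last (24 from 22, through 23).** The O1–C2 bond is cut and the two MOM ethers and the Boc group are put back, which leads to ynone 22. The alternative of unmasking the phenols and acetylating the ring under Friedel–Crafts conditions would put a Lewis acid on the electron-rich benzylic carbamate, which is exactly the situation that endangers C2'. Ynone 22 already holds C2, C3, C4 and the phenyl group at the right oxidation level. The forward reaction must close the six-membered ring and not the five-membered aurone, which is secured by first adding a secondary amine to give enaminone 23, and it must deprotect without ionising the C2'–N1' bond.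

**C4a–C4 bond (22 from 21, from 18 and 19).** Cutting the aryl–carbonyl bond gives aryl bromide 18 and ynal 19, joined through aryllithium 20 to alcohol 21, which is oxidised. This replaces electrophilic acylation by a site-defined aryl anion, and 19 has no enolisable hydrogen that a hindered aryllithium could remove. The forward step needs halogen–lithium exchange to outrun deprotonation next to the carbamate nitrogen.

**C–Br and ring saturation (18 from 16 from 15).** The bromine is removed and then two hydrogens, giving tetrahydropyridine 15. Bromination comes after hydrogenation because catalytic hydrogenation would remove the halogen. The local symmetry of ring A in 16 means that a single monobromide can form.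

**C4'=C5' bond (15 from 14).** The ring alkene is cut to the acyclic diene 14. Against closure at N1'–C6' by alkylation or at N1'–C2' by amination, this cut uses the one bond of the piperidine that is remote from the hindered aryl group, and it leaves an acyclic precursor built from an aldehyde and two allyl units. The forward metathesis must favour ring closure over oligomerisation and alkene migration and must leave C2' alone.

**Nitrogen substituents (14 from 13 and 9; 13 from 10 through 12).** The N1'–C6' bond is cut to carbamate 13 and allyl bromide 9, and the Boc group is traced back to the sulfinyl group of 10 by way of amine 12. A carbamate is chosen because it makes nitrogen non-basic for the metathesis, survives hydrogenation, bromination, an aryllithium at low temperature and buffered oxidation, and leaves in the same final acid step as the MOM ethers.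

**C2'–C3' bond and the stereocentre (10 from 8 and 9).** The homoallyl arm is cut at C2'–C3', giving sulfinyl aldimine 8 and a second equivalent of 9. Asymmetric reduction or amination of an aryl ketone was the neighbouring option, but a ketone flanked by two ortho oxygens is twisted and shielded, whereas the aldimine CH carbon remains open to a nucleophile. The forward addition must deliver allyl to the Re face of 8.

**Ring A aldehyde (8 from 6 and 7; 6 from 3 and 4 through 5; 3 from 1 and 2).** The imine is cut to aldehyde 6 and sulfinamide 7, the formyl carbon to aryllithium 5 and formamide 4, and the two acetals to 5-methoxyresorcinol 1 and chloromethyl ether 2. The MOM groups earn their place three times: they direct lithiation of 3 to the carbon between them, they stabilise aryllithium 20 later, and they are removed in the final acid step.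

## Roads not taken

**Alternative 1:** The cut runs through ring C at C4a–C4, C3–C4 and O1–C2. The pyranone would be assembled last from ortho-iodophenol A2 (tert-butyl (2R)-2-(2,6-dihydroxy-3-iodo-4-methoxyphenyl)piperidine-1-carboxylate), phenylacetylene A3 and carbon monoxide A4.

- **Forward step:** PdCl2(PPh3)2 in an amine solvent would insert A4 into the aryl–palladium bond, couple the acyl complex with A3 and let the neighbouring phenol close onto the ynone, giving the carbamate-protected flavone A1 in one operation.
- **Merits:** One catalytic step builds all of ring C and no organolithium meets the carbamate. Counted from 16 the end-game is as long as the chosen one (unmasking, iodination, annulation, carbamate removal against bromination, addition, oxidation, cyclisation).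
- **Weak points:** It says nothing about C2' or the piperidine and would have to be grafted onto a piperidine synthesis such as the present one. A2 requires cleavage of the acetals with the carbamate in place and mono-iodination of a free, very electron-rich resorcinol that is prone to over-halogenation and oxidation. The iodide of A2 is electron-rich and flanked by OH and OMe, where insertion of A4 is slow against direct alkynylation (leading to a benzofuran) and where five-membered closure to an aurone also competes.
- **Comparison:** Against its catalytic economy the chosen plan sets a halogenation on the fully protected ring, a non-enolisable electrophile for the C4a–C4 bond and an enaminone that can only close to the six-membered ring. It pays for this with a stoichiometric organolithium step.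

**Alternative 2:** The cut is at C2'–C3' and N1'–C6'. The N-tosyl imine A6 of aldehyde 6 and the silyloxy diene A7 ((E)-1-methoxy-3-(trimethylsilyloxy)buta-1,3-diene) would combine under Cu(CH3CN)4PF6 and a chiral bisphosphine in an aza-Diels–Alder (Mannich–cyclisation) reaction to give dihydropyridinone A5.

- **Merits:** Ring, two bonds and the stereocentre come from one catalytic step, two steps from 6 against five for the route to 15. In step count to the ring and in the use of chirality it is the better road.
- **Weak points:** A6 is di-ortho-substituted, twisted and electron-rich, a poor electrophile for which enantioselectivity in this catalysis is unproven. A5 carries a C4' ketone and a C5'=C6' enamide bond that the target lacks, so conjugate reduction and deoxygenation add about three redox steps. The sulfonyl group would have to be removed reductively from a benzylic nitrogen on an electron-rich ring, with the risk of C–N cleavage, and replaced by a carbamate before ring C is built.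
- **Comparison:** After these corrections the way from 6 to 16 is longer than the six steps used here. The chosen plan gives up catalytic induction for a stoichiometric auxiliary, but its ring-closure product 15 differs from the needed piperidine only by one alkene.

**Alternative 3:** The cut is at N1'–C2' and N1'–C6'. The ω-chloro ketone A9 (5-chloro-1-[4-methoxy-2,6-bis(methoxymethoxy)phenyl]pentan-1-one), one acylation away from aryllithium 5, would be aminated by an (R)-selective ω-transaminase with its pyridoxal cofactor and a sacrificial amine donor. The (R)-amine A10 would then displace chloride to give piperidine A8.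

- **Merits:** If an enzyme accepted A9 this would be the shortest road by a wide margin: A8 in three steps from 1, against eight steps to 16 here, with no auxiliary, no metal and no nitrogen protecting group in the ring-forming step.
- **Weak points:** Transaminases rely on one large and one small carbonyl substituent and take aryl ketones whose ring is unhindered. In A9 the carbonyl lies between a four-carbon chain and a 2,6-dialkoxyaryl group that is twisted out of conjugation, so both substituents are large and the carbonyl is shielded. Such ketones fall outside the usual substrate range and would call for enzyme engineering, and A9 is lipophilic and poorly soluble in buffer.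
- **Comparison:** The chosen plan sets predictability against this step economy: its stereocentre is formed by addition to an aldimine CH carbon, which stays accessible despite the two ortho groups.

Key step: step 7

Assumption: the (S)-sulfinyl aldimine 8 is taken to react through the usual metal-chelated transition state, so that allyl is delivered to its Re face and C2' forms as R; the configuration of 10 is to be confirmed before the route is carried on.

## Route

Step 1
Reactants: 1 5-methoxyresorcinol (5-methoxybenzene-1,3-diol); 2 chloromethyl methyl ether
Product: 3 1-methoxy-3,5-bis(methoxymethoxy)benzene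
Conditions: NaH (2.5 equiv), DMF, 0 °C; then 2 (2.4 equiv), 0 °C to rt
Reagents that add atoms: chloromethyl methyl ether, COCCl
Why: Williamson-type O-alkylation of both phenoxides with the α-chloro ether (acetal protection); the two hydroxyl groups are equivalent, so exhaustive alkylation should give a single product.

Step 2
Reactants: 3 1-methoxy-3,5-bis(methoxymethoxy)benzene; 4 N,N-dimethylformamide
Product: 6 4-methoxy-2,6-bis(methoxymethoxy)benzaldehyde, via aryllithium 5 (not isolated)
Conditions: n-BuLi (1.1 equiv), TMEDA (1.1 equiv), THF, 0 °C; then 4, 0 °C to rt; H2O
Reagents that add atoms: N,N-dimethylformamide, CN(C)C=O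
Why: Directed ortho-metalation; the CH between the two MOM acetals is the most acidic and doubly coordinated site, so lithiation should occur there and not next to the methoxy group, and formylation of 5 with the formamide gives the aldehyde on work-up.

Step 3
Reactants: 6 4-methoxy-2,6-bis(methoxymethoxy)benzaldehyde; 7 (S)-2-methylpropane-2-sulfinamide
Product: 8 (S)-N-[(E)-[4-methoxy-2,6-bis(methoxymethoxy)phenyl]methylidene]-2-methylpropane-2-sulfinamide
Conditions: Ti(OEt)4 (2 equiv), THF, 65 °C
Reagents that add atoms: (S)-2-methylpropane-2-sulfinamide, CC(C)(C)[S@](=O)N
Why: Ti(OEt)4-mediated condensation of an aldehyde with tert-butanesulfinamide; the titanium alkoxide acts as Lewis acid and water scavenger, which suits a hindered, electron-rich aldehyde, and only the E-aldimine is expected.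

Step 4
Reactants: 8 (S)-N-[(E)-[4-methoxy-2,6-bis(methoxymethoxy)phenyl]methylidene]-2-methylpropane-2-sulfinamide; 9 allyl bromide
Product: 10 (S)-N-[(1R)-1-[4-methoxy-2,6-bis(methoxymethoxy)phenyl]but-3-en-1-yl]-2-methylpropane-2-sulfinamide
Conditions: In powder (1.5 equiv), 9 (2 equiv), THF, 60 °C
Reagents that add atoms: allyl bromide, C=CCBr
Why: Barbier-type indium-mediated allylation of an N-tert-butanesulfinyl aldimine; indium bound to the imine nitrogen and the sulfinyl oxygen holds a chair-like six-membered transition state, so allyl should add to the Re face of the (S)-sulfinyl E-aldimine, anti to tert-butyl, setting C2' as R, and the two diastereomers are separable on silica if selectivity falls short.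

Step 5
Reactants: 10 (S)-N-[(1R)-1-[4-methoxy-2,6-bis(methoxymethoxy)phenyl]but-3-en-1-yl]-2-methylpropane-2-sulfinamide; 11 di-tert-butyl dicarbonate
Product: 13 tert-butyl N-[(1R)-1-[4-methoxy-2,6-bis(methoxymethoxy)phenyl]but-3-en-1-yl]carbamate, via primary amine 12 (not isolated)
Conditions: HCl (2 equiv, 4 M in dioxane), MeOH, 0 °C; then aq. NaHCO3, 11, THF, rt
Reagents that add atoms: di-tert-butyl dicarbonate, CC(C)(C)OC(=O)OC(=O)OC(C)(C)C
Why: Acidolysis of the sulfinamide S–N bond is fast at 0 °C with two equivalents of HCl in methanol (the sulfinyl group leaves as its methyl ester), conditions under which aryl MOM acetals, which need warm or prolonged acid, should persist; amine 12 is then acylated by the dicarbonate under bicarbonate (carbamate formation).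

Step 6
Reactants: 13 tert-butyl N-[(1R)-1-[4-methoxy-2,6-bis(methoxymethoxy)phenyl]but-3-en-1-yl]carbamate; 9 allyl bromide
Product: 14 tert-butyl N-allyl-N-[(1R)-1-[4-methoxy-2,6-bis(methoxymethoxy)phenyl]but-3-en-1-yl]carbamate
Conditions: NaH (1.5 equiv), DMF, 0 °C; then 9 (2 equiv), 0 °C to rt
Reagents that add atoms: allyl bromide, C=CCBr
Why: N-alkylation of a carbamate anion with an allylic halide; the carbamate N–H is the only acidic site and the benzylic C–H is not removed by hydride, so C2' should keep its configuration.

Step 7
Reactants: 14 tert-butyl N-allyl-N-[(1R)-1-[4-methoxy-2,6-bis(methoxymethoxy)phenyl]but-3-en-1-yl]carbamate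
Product: 15 tert-butyl (2R)-2-[4-methoxy-2,6-bis(methoxymethoxy)phenyl]-3,6-dihydropyridine-1(2H)-carboxylate
Conditions: second-generation Grubbs catalyst RuCl2(=CHPh)(H2IMes)(PCy3) (3 mol %), CH2Cl2 (0.01 M), 40 °C
Reagents that add atoms: none
Why: Ring-closing olefin metathesis of an N-allyl-N-homoallyl carbamate, the established way to N-Boc-1,2,3,6-tetrahydropyridines. The ruthenium benzylidene exchanges onto the less hindered N-allyl terminus by [2+2] cycloaddition and cycloreversion (styrene leaves in the first turnover only), the new alkylidene adds across the homoallyl alkene to a ruthenacyclobutane, and its cycloreversion releases the ring alkene and a ruthenium methylidene that carries the chain with loss of ethylene. The six-membered ring closes from a 1,7-diene by formation of the endocyclic C4'=C5' bond, the two terminal CH2 groups being excised, so the alkene is necessarily Z. No stereocentre is created, and C2' is not allylic to either reacting alkene, so its R configuration should pass through unchanged. The selectivity required is ring closure over intermolecular metathesis and over migration of the terminal alkenes: high dilution and the escape of ethylene favour closure, the carbamate removes the Lewis basicity of nitrogen that would tie up ruthenium, and its restricted rotation together with the branched C2' substituent keeps the two alkenyl arms on the same side of the N1'–C2' bond. The MOM oxygens are too far from either alkene to chelate the carbene, and both alkenes are terminal and unhindered although the aryl group is bulky.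

Step 8
Reactants: 15 tert-butyl (2R)-2-[4-methoxy-2,6-bis(methoxymethoxy)phenyl]-3,6-dihydropyridine-1(2H)-carboxylate
Product: 16 tert-butyl (2R)-2-[4-methoxy-2,6-bis(methoxymethoxy)phenyl]piperidine-1-carboxylate
Conditions: H2 (1 atm), 10% Pd/C, EtOAc, rt
Reagents that add atoms: none
Why: Heterogeneous catalytic hydrogenation of a cis-disubstituted ring alkene in a neutral solvent; the carbamate and the aryl acetals are inert, and the benzylic C–N bond of a carbamate should not be hydrogenolysed at one atmosphere and room temperature.

Step 9
Reactants: 16 tert-butyl (2R)-2-[4-methoxy-2,6-bis(methoxymethoxy)phenyl]piperidine-1-carboxylate; 17 N-bromosuccinimide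
Product: 18 tert-butyl (2R)-2-[3-bromo-4-methoxy-2,6-bis(methoxymethoxy)phenyl]piperidine-1-carboxylate
Conditions: 17 (1.0 equiv), MeCN, 0 °C
Reagents that add atoms: N-bromosuccinimide, O=C1CCC(=O)N1Br
Why: Electrophilic aromatic bromination of a 1,3,5-trioxygenated ring; the two free ring positions are equivalent by rotation about the aryl–C2' bond, so one monobromide is expected, and one equivalent at 0 °C should stop there because the halogen and the added crowding slow a second substitution.

Step 10
Reactants: 18 tert-butyl (2R)-2-[3-bromo-4-methoxy-2,6-bis(methoxymethoxy)phenyl]piperidine-1-carboxylate; 19 3-phenylprop-2-ynal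
Product: 21 tert-butyl (2R)-2-[3-(1-hydroxy-3-phenylprop-2-yn-1-yl)-4-methoxy-2,6-bis(methoxymethoxy)phenyl]piperidine-1-carboxylate (both carbinol epimers), via aryllithium 20 (not isolated)
Conditions: n-BuLi (1.05 equiv), THF, −78 °C; then 19, −78 °C; H2O
Reagents that add atoms: 3-phenylprop-2-ynal, O=CC#Cc1ccccc1
Why: Bromine–lithium exchange at −78 °C is far faster than deprotonation next to the carbamate nitrogen or attack at the Boc carbonyl and gives aryllithium 20, stabilised by the flanking acetal oxygen; 1,2-addition to the non-enolisable ynal forms the C4a–C4 bond, and the uncontrolled carbinol centre is removed in step 11.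

Step 11
Reactants: 21 tert-butyl (2R)-2-[3-(1-hydroxy-3-phenylprop-2-yn-1-yl)-4-methoxy-2,6-bis(methoxymethoxy)phenyl]piperidine-1-carboxylate
Product: 22 tert-butyl (2R)-2-[4-methoxy-2,6-bis(methoxymethoxy)-3-(3-phenylprop-2-ynoyl)phenyl]piperidine-1-carboxylate
Conditions: Dess–Martin periodinane (1.3 equiv), NaHCO3, CH2Cl2, 0 °C to rt
Reagents that add atoms: none
Why: Dess–Martin oxidation of a secondary benzylic propargylic alcohol to the ynone; the bicarbonate buffer keeps acetic acid from the acetals and from the doubly activated alcohol, which could otherwise ionise (Meyer–Schuster-type rearrangement), so crude 21 is best oxidised without chromatography.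

Step 12
Reactants: 22 tert-butyl (2R)-2-[4-methoxy-2,6-bis(methoxymethoxy)-3-(3-phenylprop-2-ynoyl)phenyl]piperidine-1-carboxylate
Product: 24 7-hydroxy-5-methoxy-2-phenyl-8-[(2R)-piperidin-2-yl]-4H-chromen-4-one, via enaminone 23 (not isolated)
Conditions: Et2NH (3 equiv), MeOH, rt; then HCl (3 M in MeOH), 50 °C; aq. NaHCO3
Reagents that add atoms: none
Why: Conjugate addition of the secondary amine to the ynone gives enaminone 23 and fixes C2 as the only electrophilic carbon; HCl in methanol then cleaves both MOM acetals and the Boc group, and the phenol ortho to the carbonyl displaces diethylamine by addition–elimination, the known enaminone-to-chromone cyclisation, which can only give the six-membered ring. By then ring A is an aryl ketone, which disfavours ionisation of the C2'–N1' bond, and the free base is released with bicarbonate without heating.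

## Compound list

1 | 5-methoxyresorcinol (5-methoxybenzene-1,3-diol) | COc1cc(O)cc(O)c1 | starting material
2 | chloromethyl methyl ether | COCCl | starting material
3 | 1-methoxy-3,5-bis(methoxymethoxy)benzene | COCOc1cc(OC)cc(OCOC)c1 | intermediate
4 | N,N-dimethylformamide | CN(C)C=O | starting material
5 | [4-methoxy-2,6-bis(methoxymethoxy)phenyl]lithium | [Li]c1c(OCOC)cc(OC)cc1OCOC | intermediate
6 | 4-methoxy-2,6-bis(methoxymethoxy)benzaldehyde | COCOc1cc(OC)cc(OCOC)c1C=O | intermediate
7 | (S)-2-methylpropane-2-sulfinamide | CC(C)(C)[S@](=O)N | starting material
8 | (S)-N-[(E)-[4-methoxy-2,6-bis(methoxymethoxy)phenyl]methylidene]-2-methylpropane-2-sulfinamide | COCOc1cc(OC)cc(OCOC)c1/C=N/[S@@](=O)C(C)(C)C | intermediate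
9 | allyl bromide | C=CCBr | starting material
10 | (S)-N-[(1R)-1-[4-methoxy-2,6-bis(methoxymethoxy)phenyl]but-3-en-1-yl]-2-methylpropane-2-sulfinamide | COCOc1cc(OC)cc(OCOC)c1[C@@H](CC=C)N[S@@](=O)C(C)(C)C | intermediate
11 | di-tert-butyl dicarbonate | CC(C)(C)OC(=O)OC(=O)OC(C)(C)C | starting material
12 | (1R)-1-[4-methoxy-2,6-bis(methoxymethoxy)phenyl]but-3-en-1-amine (formed as its hydrochloride, freed by NaHCO3) | COCOc1cc(OC)cc(OCOC)c1[C@@H](CC=C)N | intermediate
13 | tert-butyl N-[(1R)-1-[4-methoxy-2,6-bis(methoxymethoxy)phenyl]but-3-en-1-yl]carbamate | COCOc1cc(OC)cc(OCOC)c1[C@@H](CC=C)NC(=O)OC(C)(C)C | intermediate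
14 | tert-butyl N-allyl-N-[(1R)-1-[4-methoxy-2,6-bis(methoxymethoxy)phenyl]but-3-en-1-yl]carbamate | COCOc1cc(OC)cc(OCOC)c1[C@@H](CC=C)N(CC=C)C(=O)OC(C)(C)C | intermediate
15 | tert-butyl (2R)-2-[4-methoxy-2,6-bis(methoxymethoxy)phenyl]-3,6-dihydropyridine-1(2H)-carboxylate | COCOc1cc(OC)cc(OCOC)c1[C@H]1CC=CCN1C(=O)OC(C)(C)C | intermediate
16 | tert-butyl (2R)-2-[4-methoxy-2,6-bis(methoxymethoxy)phenyl]piperidine-1-carboxylate | COCOc1cc(OC)cc(OCOC)c1[C@H]1CCCCN1C(=O)OC(C)(C)C | intermediate
17 | N-bromosuccinimide | O=C1CCC(=O)N1Br | starting material
18 | tert-butyl (2R)-2-[3-bromo-4-methoxy-2,6-bis(methoxymethoxy)phenyl]piperidine-1-carboxylate | COCOc1cc(OC)c(Br)c(OCOC)c1[C@H]1CCCCN1C(=O)OC(C)(C)C | intermediate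
19 | 3-phenylprop-2-ynal | O=CC#Cc1ccccc1 | starting material
20 | [3-[(2R)-1-(tert-butoxycarbonyl)piperidin-2-yl]-6-methoxy-2,4-bis(methoxymethoxy)phenyl]lithium | COCOc1cc(OC)c([Li])c(OCOC)c1[C@H]1CCCCN1C(=O)OC(C)(C)C | intermediate
21 | tert-butyl (2R)-2-[3-(1-hydroxy-3-phenylprop-2-yn-1-yl)-4-methoxy-2,6-bis(methoxymethoxy)phenyl]piperidine-1-carboxylate (both carbinol epimers) | COCOc1cc(OC)c(C(O)C#Cc2ccccc2)c(OCOC)c1[C@H]1CCCCN1C(=O)OC(C)(C)C | intermediate
22 | tert-butyl (2R)-2-[4-methoxy-2,6-bis(methoxymethoxy)-3-(3-phenylprop-2-ynoyl)phenyl]piperidine-1-carboxylate | COCOc1cc(OC)c(C(=O)C#Cc2ccccc2)c(OCOC)c1[C@H]1CCCCN1C(=O)OC(C)(C)C | intermediate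
23 | tert-butyl (2R)-2-[3-[3-(diethylamino)-3-phenylprop-2-enoyl]-4-methoxy-2,6-bis(methoxymethoxy)phenyl]piperidine-1-carboxylate (alkene geometry not defined) | COCOc1cc(OC)c(C(=O)C=C(N(CC)CC)c2ccccc2)c(OCOC)c1[C@H]1CCCCN1C(=O)OC(C)(C)C | intermediate
24 | 7-hydroxy-5-methoxy-2-phenyl-8-[(2R)-piperidin-2-yl]-4H-chromen-4-one | COc1cc(O)c([C@H]2CCCCN2)c2oc(-c3ccccc3)cc(=O)c12 | target

## Step count and least certain steps

Total step count: 12. Longest linear sequence: 12 steps, all in one line from 1.

**Step 7 (key step).** Intermolecular metathesis to oligomers, or migration of the terminal alkenes by ruthenium hydride species, may compete if the bulky aryl group and slow carbamate rotation keep the two arms apart. The fallback leaves metathesis and closes the ring at N1'–C6' by alkylation, setting out from aldimine 8 and rejoining at 16.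
- 4-Chlorobutylmagnesium bromide F1 (from 1-bromo-4-chlorobutane and Mg) would be added to 8 in CH2Cl2 at −48 °C under the same chelate control, to give (S)-N-[(1R)-5-chloro-1-arylpentyl]sulfinamide F2.
- LiN(SiMe3)2 in THF would close the ring to the N-sulfinyl piperidine F3.
- HCl in methanol at 0 °C would give piperidine hydrochloride F4, and bicarbonate with 11 would give 16.

**Step 4.** Facial selectivity may erode, or addition may be slow, because the ortho MOM oxygens can compete with the sulfinyl oxygen for the metal and the di-ortho-substituted ring twists out of the imine plane. The fallback drops auxiliary control, setting out from aldehyde 6 and rejoining at 13.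
- Three-component aminoallylation of 6 with aqueous ammonia and allylboronic acid pinacol ester would give the racemic homoallylamine F5.
- The dicarbonate 11 would convert it to the racemic carbamate F6, which would be resolved by preparative chromatography on a chiral stationary phase to give 13.

**Step 5.** Partial loss of the MOM acetals may accompany acidolysis of the sulfinamide. The fallback accepts complete loss and re-protects, setting out from 10 and rejoining at 13.
- Excess HCl in methanol at room temperature would give the aminoresorcinol hydrochloride F7.
- Bicarbonate and 11 would give the N-Boc resorcinol F8, and 2 with i-Pr2NEt in CH2Cl2 would restore both acetals to give 13.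

**Step 10.** Proton transfer to the hindered aryllithium (loss of bromine without C–C bond formation), deprotonation at C2' with loss of configuration, or attack at the carbamate may compete with exchange and addition. The fallback replaces the organolithium by cross-coupling, setting out from 18 and rejoining at the target 24.
- Stille coupling of 18 with tributyl(1-ethoxyvinyl)stannane and Pd(PPh3)4 in toluene at 100 °C would give the enol ether F9, and brief dilute aqueous acid at room temperature would give the methyl ketone F10.
- C-benzoylation of its lithium enolate (LiN(SiMe3)2, benzoyl chloride, THF, −78 °C), the direct form of the Baker–Venkataraman sequence, would give the 1,3-diketone F11.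
- HCl in methanol at 50 °C would remove the acetals and the carbamate and cyclodehydrate F11 to 24.

**Step 12.** Reversible ionisation of the C2'–N1' bond in warm acid before the carbamate has left could erode enantiopurity, and incomplete amine addition could allow five-membered closure. The fallback separates ring closure from nitrogen deprotection, setting out from 22 and rejoining at 24.
- After the diethylamine addition, pyridinium p-toluenesulfonate in methanol at 50 °C would remove the acetals and close ring C while the carbamate stays, giving the carbamate-protected flavone F12 (the same structure as A1).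
- CF3CO2H in CH2Cl2 at 0 °C would then remove the Boc group from the now electron-poor ring to give 24.

## Further compounds

F1 | step 7 | 4-chlorobutylmagnesium bromide | ClCCCC[Mg]Br
F2 | step 7 | (S)-N-[(1R)-5-chloro-1-[4-methoxy-2,6-bis(methoxymethoxy)phenyl]pentyl]-2-methylpropane-2-sulfinamide | COCOc1cc(OC)cc(OCOC)c1[C@@H](CCCCCl)N[S@@](=O)C(C)(C)C
F3 | step 7 | (2R)-2-[4-methoxy-2,6-bis(methoxymethoxy)phenyl]-1-[(S)-2-methylpropane-2-sulfinyl]piperidine | COCOc1cc(OC)cc(OCOC)c1[C@H]1CCCCN1[S@@](=O)C(C)(C)C
F4 | step 7 | (2R)-2-[4-methoxy-2,6-bis(methoxymethoxy)phenyl]piperidine hydrochloride | COCOc1cc(OC)cc(OCOC)c1[C@H]1CCCCN1.Cl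
F5 | step 4 | racemic 1-[4-methoxy-2,6-bis(methoxymethoxy)phenyl]but-3-en-1-amine | COCOc1cc(OC)cc(OCOC)c1C(CC=C)N
F6 | step 4 | racemic tert-butyl N-[1-[4-methoxy-2,6-bis(methoxymethoxy)phenyl]but-3-en-1-yl]carbamate | COCOc1cc(OC)cc(OCOC)c1C(CC=C)NC(=O)OC(C)(C)C
F7 | step 5 | 2-[(1R)-1-aminobut-3-en-1-yl]-5-methoxybenzene-1,3-diol hydrochloride | COc1cc(O)c([C@@H](CC=C)N)c(O)c1.Cl
F8 | step 5 | tert-butyl N-[(1R)-1-(2,6-dihydroxy-4-methoxyphenyl)but-3-en-1-yl]carbamate | COc1cc(O)c([C@@H](CC=C)NC(=O)OC(C)(C)C)c(O)c1
F9 | step 10 | tert-butyl (2R)-2-[3-(1-ethoxyethenyl)-4-methoxy-2,6-bis(methoxymethoxy)phenyl]piperidine-1-carboxylate | COCOc1cc(OC)c(C(=C)OCC)c(OCOC)c1[C@H]1CCCCN1C(=O)OC(C)(C)C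
F10 | step 10 | tert-butyl (2R)-2-[3-acetyl-4-methoxy-2,6-bis(methoxymethoxy)phenyl]piperidine-1-carboxylate | COCOc1cc(OC)c(C(C)=O)c(OCOC)c1[C@H]1CCCCN1C(=O)OC(C)(C)C
F11 | step 10 | tert-butyl (2R)-2-[4-methoxy-2,6-bis(methoxymethoxy)-3-(3-oxo-3-phenylpropanoyl)phenyl]piperidine-1-carboxylate | COCOc1cc(OC)c(C(=O)CC(=O)c2ccccc2)c(OCOC)c1[C@H]1CCCCN1C(=O)OC(C)(C)C
F12 | step 12 | tert-butyl (2R)-2-(7-hydroxy-5-methoxy-4-oxo-2-phenyl-4H-chromen-8-yl)piperidine-1-carboxylate | COc1cc(O)c([C@H]2CCCCN2C(=O)OC(C)(C)C)c2oc(-c3ccccc3)cc(=O)c12
A1 | alternative 1 | tert-butyl (2R)-2-(7-hydroxy-5-methoxy-4-oxo-2-phenyl-4H-chromen-8-yl)piperidine-1-carboxylate | COc1cc(O)c([C@H]2CCCCN2C(=O)OC(C)(C)C)c2oc(-c3ccccc3)cc(=O)c12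
A2 | alternative 1 | tert-butyl (2R)-2-(2,6-dihydroxy-3-iodo-4-methoxyphenyl)piperidine-1-carboxylate | COc1cc(O)c([C@H]2CCCCN2C(=O)OC(C)(C)C)c(O)c1I
A3 | alternative 1 | phenylacetylene | C#Cc1ccccc1
A4 | alternative 1 | carbon monoxide | [C-]#[O+]
A5 | alternative 2 | (2R)-2-[4-methoxy-2,6-bis(methoxymethoxy)phenyl]-1-tosyl-2,3-dihydropyridin-4(1H)-one | COCOc1cc(OC)cc(OCOC)c1[C@H]1CC(=O)C=CN1S(=O)(=O)c1ccc(C)cc1
A6 | alternative 2 | N-[(E)-[4-methoxy-2,6-bis(methoxymethoxy)phenyl]methylidene]-4-methylbenzenesulfonamide | COCOc1cc(OC)cc(OCOC)c1/C=N/S(=O)(=O)c1ccc(C)cc1
A7 | alternative 2 | (E)-1-methoxy-3-(trimethylsilyloxy)buta-1,3-diene | CO/C=C/C(=C)O[Si](C)(C)C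
A8 | alternative 3 | (2R)-2-[4-methoxy-2,6-bis(methoxymethoxy)phenyl]piperidine | COCOc1cc(OC)cc(OCOC)c1[C@H]1CCCCN1
A9 | alternative 3 | 5-chloro-1-[4-methoxy-2,6-bis(methoxymethoxy)phenyl]pentan-1-one | COCOc1cc(OC)cc(OCOC)c1C(=O)CCCCCl
A10 | alternative 3 | (1R)-5-chloro-1-[4-methoxy-2,6-bis(methoxymethoxy)phenyl]pentan-1-amine | COCOc1cc(OC)cc(OCOC)c1[C@@H](CCCCCl)N
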